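A small charge of initiator, 0.52 mM, stands in each of these flasks, and the length asked for is monomer in chains divided by chains begun. So the dispute is about how many chains that charge begins.

| setting | south-east | north-west | spring | dusk |
|---|---|---|---|---|
| free monomer | 14 mM | 25 mM | 20 mM | 40 mM |
| protic impurity | 20 mM | 20 mM | 20.0 mM | 20.0 mM |
| initiator | 0.52 mM | 0.52 mM | 0.52 mM | 0.52 mM |
| remark | run made earlier | run made earlier |  |  |
| time |  |  | 10 d | 10 d |

| run | time / d | monomer in chains / % | free monomer / % |
|---|---|---|---|
| south-east | 0.625 | 0.6 | 87.7 |
| south-east | 2.08 | 2.1 | 66.8 |
| south-east | 4.00 | 4.4 | 48.1 |
| south-east | 5.00 | 5.0 | 41.5 |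
| south-east | 8.00 | 8.3 | 27.4 |
| south-east | 10.0 | 8.3 | 20.5 |
| north-west | 1.67 | 2.5 | 73.6 |
| north-west | 3.00 | 5.5 | 58.4 |
| north-west | 5.00 | 9.9 | 44.6 |
| north-west | 6.00 | 11.9 | 39.1 |
| north-west | 8.00 | 14.0 | 31.6 |
| north-west | 10.0 | 16.2 | 26.1 |

(readings scatter by 0.3 percentage points)

* which of the two ends with the longer chains by the average number of monomer units in a chain (chains begun, living or dead) ("neither" if they lie within 10%) (spring / dusk / neither)
* average number of monomer units in a chain (chains begun, living or dead) at the end, spring
* average number of monomer units in a chain (chains begun, living or dead) at the end, dusk

- the average divides the monomer in chains by the number of chains begun, living and dead together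
- the numbers in the tables scatter with a standard deviation of 0.3 percentage points
- what may be going on: free monomer + initiator -> living end + monomer in chains; free monomer + living end -> monomer in chains + living end; initiator -> spent initiator; protic impurity + free monomer -> quenched substrate
- the earlier runs do not show the number of chains; that part of a forecast is a guess

Ida holds that each initiator begins one chain, so spring and dusk have the same count. Ben holds that initiator also dies on its own, so a larger charge of free monomer wins it more chains.

Ben brings a test. Growth runs as c(free monomer) times c(living end), so the gain in monomer in chains per day, per unit of free monomer, is a pseudo-first-order constant that follows c(living end). From 5.00 d to 10.0 d, south-east reads 0.0213 /d. From 5.00 d to 10.0 d, north-west reads 0.0356 /d.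

Dividing the logarithm of their ratio by the logarithm of the ratio of charges gives 0.889, the count order: the power of the free monomer charge that c(living end) follows. Ida needs zero here and Ben one. This reading is rough, given the scatter, but it lies nearer Ben.

Both accept the same treatment of the final monomer in chains, whose order in the charge reads 2.15. Going from spring to dusk, Ida's fixed count therefore lengthens chains by a factor 4.45, and my reckoning with the count order gives 2.40. Neither figure gives an absolute length, since the runs show no count.

The forecast, on Ben's side but from its own stepwise reckoning and a guessed count, names dusk, with 30 for spring and 68 for dusk. Its ground is that initiator decay “beats initiation and the yield is low”.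

The simulation gives dusk, with 55.2 for spring and 120 for dusk, a factor 2.17.

    free monomer + initiator → living end + monomer in chains (k = 0.00276 /M/min)
    free monomer + living end → monomer in chains + living end, rate k2*[living end]*[free monomer] (k = 0.478 /M/min)
    initiator → spent initiator (k = 4.38 × 10⁻⁴ /min)
    protic impurity + free monomer → quenched substrate (k = 0.00712 /M/min)

The count goes as Ben said: c(living end) ends at 0.0467 mM in spring and 0.0878 mM in dusk, a factor 1.88 against 1.85 from the count order. Dusk's neighbour with 100 mM of free monomer shows 2.05 against 2.26. The larger charge of free monomer is the main reason that dusk's chains are longer than spring's: with spring's charge, the dusk flask ends at 55.2 instead of 120.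

Readings and results are calculated from invented constants; scatter was added.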